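(Readings and results were generated by integration on assumed constants, and the scatter is random.)

6.13 % of the charge is the mean reading of dissolved substrate in the spring run from 40.0 s on, taken from readings of 6.1 %, 5.8 % and 6.5 %. The noon run, with a quarter of that partner, was still climbing at 14.9 %. You have to decide whether the next flask keeps 0.700 M of partner or gets more, and that hangs on how much substrate stands uncaptured in solution.

| flask | solid substrate | partner | protic impurity | remark | time |
|---|---|---|---|---|---|
| noon | 1 M | 0.35 M | 0.050 M | run made earlier |  |
| spring | 1 M | 1.4 M | 0.050 M | run made earlier |  |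
| midnight | 0.50 M | 0.70 M | 0.050 M | run made earlier |  |
| flask | 1.0 M | 0.700 M | 0.0500 M |  | 2.0 min |

| run | time / s | target / % | dissolved substrate / % |
|---|---|---|---|
| noon | 10.0 | 0.1 | 1.8 |
| noon | 15.0 | 1.8 | 5.0 |
| noon | 25.0 | 0 | 6.8 |
| noon | 40.0 | 2.0 | 10.1 |
| noon | 60.0 | 5.0 | 12.8 |
| noon | 80.0 | 6.0 | 14.9 |
| spring | 10.0 | 0.6 | 4.1 |
| spring | 15.0 | 1.7 | 2.1 |
| spring | 25.0 | 2.9 | 3.9 |
| spring | 40.0 | 6.8 | 6.1 |
| spring | 60.0 | 10.3 | 5.8 |
| spring | 80.0 | 14.5 | 6.5 |
| midnight | 15.0 | 1.8 | 8.8 |
| midnight | 30.0 | 5.1 | 14.4 |
| midnight | 40.0 | 6.8 | 15.7 |
| midnight | 60.0 | 11.3 | 21.6 |
| midnight | 80.0 | 15.6 | 21.1 |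

(scatter of a reading: 1 percentage point)

- percentages count the solid substrate that a species holds: one side product or homo dimer counts as two
- solid, in amounts per volume of the solution: solid substrate
- the earlier runs were read with a standard deviation of 1 percentage point
- on the list of suspects stand: solid substrate <-> dissolved substrate; dissolved substrate + partner -> target; dissolved substrate + target -> side product; solid substrate + protic impurity -> quenched substrate; 2 solid substrate -> homo dimer
- at the start none of the solid substrate is in solution
- dissolved substrate means what is dissolved; the solid is not counted in it

* amount of target at 2.0 min, in percent of the solid substrate charged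
* concentration of dissolved substrate in solution at 2.0 min, in percent of saturation

Here is my own reckoning. Call the level 12.3 % the fraction of the charge at which dissolved substrate stands once the feed from the solid equals its capture by partner. I treat capture as pseudo-first-order in dissolved substrate, with partner near its charge, and I assume the feed stays as in the spring run. The level then goes inversely with partner. This flask has the same solid charge and half the spring partner, so its level is twice the spring one. On that number I would run the recipe as written and keep more partner for the run after.

The forecast says 16 % of target (13 % to 19.5 %) and 36 % of saturation (24 % to 52 %). It takes a feed that “slows as dissolved substrate builds”, and its own level of 0.13 to 0.14 M on a charge of 1.0 M is not quite mine.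

The flask gives 13.6 % of target, with dissolved substrate at 36.1 % of saturation.

    solid substrate ⇌ dissolved substrate, rate k1*(cs1 - [dissolved substrate]) while solid is left; crystals form when [dissolved substrate] > cs1 (solubility = 0.340 M, k = 0.0110 /s)
    dissolved substrate + partner → target (k = 0.0250 /M/s)
    dissolved substrate + target → side product (k = 0.0400 /M/s)
    solid substrate + protic impurity → quenched substrate (k = 0.0360 /M/s)
    2 solid substrate → homo dimer (k = 0.00510 /M/s)

At 2.00 min this flask makes dissolved substrate 1.04 times as fast as it uses it up, each step taken net, and holds 12.3 % against the level of 12.3 % reckoned from the spring readings. For the neighbour flask charged with 2.8 M of partner, the same rule gives 3.07 %, but at 2.00 min that neighbour holds more, 4.43 % of dissolved substrate, beside 29.1 % of target.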